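The route builds the benzenoid ring of the 5',7'-dihydroxycoumarin half (ring B, primed locants) from a four-membered ring. The key step exploits three things in that ring: the 1,4-relationship of O–C5' and O–C8', the C6'–H/C7'–O pair that a semisquarate supplies, and C4a'=C8a'–O1', which is brought in as the C=C–O unit of a lithiated dihydropyran. Thermolysis of the 4-silyloxy-4-(dihydropyranyl)-3-isopropoxycyclobutenone opens it to a dienylketene that forms C4a'–C5' and aromatises in one operation, releasing C5'–OH free and C8'–O silylated. Ring A is then grown on O8' by SNAr, Dakin oxidation, ortho-formylation and Wittig lactonisation.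

Key step: step 3

Remark 1: the carbinol oxygen of the squarate adduct is carried through the rearrangement as its TBS ether, so the two para oxygens leave the key step already distinguished and no air-sensitive free hydroquinone is handled; the carbon skeletons of precursor 7 and product 10 are otherwise unchanged.
Remark 2: every intermediate containing the acetal carbon is racemic (a diastereomer mixture where a second stereocentre exists); this centre is destroyed in step 9 and the target is achiral.

Step 1
Reactants: 1 diisopropyl squarate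
Product: 3 3-isopropoxycyclobut-3-ene-1,2-dione, via hydroxy ketone 2 (not isolated)
Conditions: LiAlH(OtBu)3, THF, −78 to −20 °C; then 6 M aq. HCl, CH2Cl2, rt
Reagents that add atoms: none
Why: Mono-1,2-reduction of one squarate carbonyl by the bulky alkoxyaluminium hydride, then acid-promoted allylic transposition with loss of isopropanol, is the established partial reduction of dialkyl squarates to semisquarates.

Step 2
Reactants: 3 3-isopropoxycyclobut-3-ene-1,2-dione; 4 2-ethoxy-3,4-dihydro-2H-pyran
Product: 7 4-[(tert-butyldimethylsilyl)oxy]-4-(6-ethoxy-5,6-dihydro-4H-pyran-2-yl)-3-isopropoxycyclobut-2-en-1-one, via alkenyllithium 5 (not isolated), via lithium alkoxide 6 (not isolated)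
Conditions: 4 (1.2 equiv), t-BuLi (1.1 equiv), THF–pentane, −78 to 0 °C; then 3, THF, −78 °C; then TBSOTf, −78 to −40 °C; aq. NaHCO3
Reagents that add atoms: tert-butyldimethylsilyl trifluoromethanesulfonate (TBSOTf), CC(C)(C)[Si](C)(C)OS(=O)(=O)C(F)(F)F
Why: Vinylic alpha-lithiation of the cyclic enol ether gives an alkenyllithium that adds 1,2 to the more electrophilic ketone-type carbonyl of 3 (the one next to C–OiPr, not the vinylogous ester carbonyl), and the tertiary lithium alkoxide is O-silylated in situ before it can ring-open; the two stereocentres are uncontrolled and irrelevant.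

Step 3
Reactants: 7 4-[(tert-butyldimethylsilyl)oxy]-4-(6-ethoxy-5,6-dihydro-4H-pyran-2-yl)-3-isopropoxycyclobut-2-en-1-one
Product: 10 8-[(tert-butyldimethylsilyl)oxy]-2-ethoxy-7-isopropoxychroman-5-ol, via dienylketene 8 (not isolated), via cyclohexadienone 9 (not isolated)
Conditions: degassed toluene, 110 °C, argon
Reagents that add atoms: none
Why: Moore rearrangement: thermal conrotatory 4π opening of the cyclobutenone gives dienylketene 8, whose ketene carbon (future C5) bonds to the enol-ether β-carbon (future C4a) in a thermal disrotatory 6π electrocyclisation that closes the six-membered carbocycle as dienone 9, and enolisation then aromatises it to phenol 10. The closest known reaction type is the thermal conversion of 4-alkenyl-4-hydroxy- or 4-silyloxy-cyclobutenones into hydroquinones or their monosilyl ethers. The selectivity needed is torquoselectivity, secured by the donor silyloxy group rotating outward so that the dihydropyranyl group sits cis to the ketene. No stereocentre is set: the acetal carbon is untouched and the transient C4a centre of 9 is erased on tautomerisation. Regiochemistry (C6–H, C7–OiPr, O1 on C8a) is inherited from step 2, and because silicon stays on the former carbinol oxygen, C8–O emerges masked and C5–OH free.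

Step 4
Reactants: 10 8-[(tert-butyldimethylsilyl)oxy]-2-ethoxy-7-isopropoxychroman-5-ol
Product: 11 tert-butyl[(2-ethoxy-5,7-diisopropoxychroman-8-yl)oxy]dimethylsilane
Conditions: i-PrOH, PPh3, DIAD, THF, 0 °C to rt
Reagents that add atoms: propan-2-ol, CC(C)O
Why: Mitsunobu etherification of the single free, unhindered phenol with a secondary alcohol proceeds under neutral conditions that leave the aryl silyl ether and the acetal intact.

Step 5
Reactants: 11 tert-butyl[(2-ethoxy-5,7-diisopropoxychroman-8-yl)oxy]dimethylsilane; 12 2-fluoro-3-methoxybenzaldehyde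
Product: 14 2-[(2-ethoxy-5,7-diisopropoxychroman-8-yl)oxy]-3-methoxybenzaldehyde, via cesium phenoxide 13 (not isolated)
Conditions: CsF, DMF, 90 °C
Reagents that add atoms: none
Why: Fluoride unmasks the phenoxide from its silyl ether and this adds to the fluoroarene activated by the ortho formyl group (SNAr through a Meisenheimer adduct), the expelled fluoride carrying the chain.

Step 6
Reactants: 14 2-[(2-ethoxy-5,7-diisopropoxychroman-8-yl)oxy]-3-methoxybenzaldehyde
Product: 16 2-[(2-ethoxy-5,7-diisopropoxychroman-8-yl)oxy]-3-methoxyphenol, via aryl formate 15 (not isolated)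
Conditions: mCPBA, CH2Cl2, 0 °C to rt; then K2CO3 (cat.), MeOH, 0 °C
Reagents that add atoms: 3-chloroperoxybenzoic acid (mCPBA), OOC(=O)c1cccc(Cl)c1
Why: Baeyer–Villiger (Dakin-type) oxidation of an ortho-aryloxybenzaldehyde proceeds by aryl migration to the formate, which mild methanolysis converts to the phenol.

Step 7
Reactants: 16 2-[(2-ethoxy-5,7-diisopropoxychroman-8-yl)oxy]-3-methoxyphenol
Product: 18 3-[(2-ethoxy-5,7-diisopropoxychroman-8-yl)oxy]-2-hydroxy-4-methoxybenzaldehyde, via salicyl alcohol 17 (not isolated)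
Conditions: MgCl2, Et3N, (CH2O)n, MeCN, reflux
Reagents that add atoms: paraformaldehyde (formaldehyde), C=O
Why: Magnesium-phenoxide-directed ortho-formylation (Casnati–Skattebøl) delivers formaldehyde only to the one free ortho carbon, which is also para to the methoxy group, and a second formaldehyde oxidises the hydroxymethyl intermediate by hydride transfer; the fully etherified ring B cannot form a phenoxide and is left alone.

Step 8
Reactants: 18 3-[(2-ethoxy-5,7-diisopropoxychroman-8-yl)oxy]-2-hydroxy-4-methoxybenzaldehyde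
Product: 20 8-[(2-ethoxy-5,7-diisopropoxychroman-8-yl)oxy]-7-methoxy-2H-chromen-2-one, via Z-cinnamate 19 (not isolated)
Conditions: Ph3P=CHCO2Et, PhNEt2, 210 °C
Reagents that add atoms: ethyl (triphenylphosphoranylidene)acetate, CCOC(=O)C=P(c1ccccc1)(c1ccccc1)c1ccccc1
Why: Wittig olefination with the stabilised ylide, then thermal E/Z equilibration and lactonisation of the Z-cinnamate at this temperature, is the standard one-pot coumarin synthesis from salicylaldehydes, and the acetal is inert to the basic medium.

Step 9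
Reactants: 20 8-[(2-ethoxy-5,7-diisopropoxychroman-8-yl)oxy]-7-methoxy-2H-chromen-2-one
Product: 22 8-[(5,7-diisopropoxy-2-oxochroman-8-yl)oxy]-7-methoxy-2H-chromen-2-one, via lactol 21 (not isolated)
Conditions: Jones reagent (CrO3, H2SO4, H2O), acetone, 0 °C
Reagents that add atoms: water, O
Why: Jones oxidation of a cyclic lactol ether: aqueous acid hydrolyses the mixed acetal to the lactol, which H2CrO4 should oxidise to the δ-lactone faster than it attacks aryl ethers or the coumarin.

Step 10
Reactants: 22 8-[(5,7-diisopropoxy-2-oxochroman-8-yl)oxy]-7-methoxy-2H-chromen-2-one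
Product: 23 8-[(5,7-diisopropoxy-2-oxo-2H-chromen-8-yl)oxy]-7-methoxy-2H-chromen-2-one
Conditions: DDQ, 1,4-dioxane, 100 °C
Reagents that add atoms: none
Why: DDQ dehydrogenation of a 3,4-dihydrocoumarin by hydride abstraction from benzylic C4', assisted by the ortho and para isopropoxy groups, followed by loss of the acidic C3' proton.

Step 11
Reactants: 23 8-[(5,7-diisopropoxy-2-oxo-2H-chromen-8-yl)oxy]-7-methoxy-2H-chromen-2-one
Product: 24 8-[(5,7-dihydroxy-2-oxo-2H-chromen-8-yl)oxy]-7-methoxy-2H-chromen-2-one
Conditions: BCl3, CH2Cl2, −78 to 0 °C; then H2O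
Reagents that add atoms: none
Why: Selective Lewis acid dealkylation: BCl3 cleaves isopropyl aryl ethers through their secondary-cation-like pathway at temperatures where a non-chelated aryl methyl ether, the diaryl ether and both lactones should survive.

Compound list
1 | diisopropyl squarate (3,4-diisopropoxycyclobut-3-ene-1,2-dione) | CC(C)OC1=C(OC(C)C)C(=O)C1=O | starting material
2 | 4-hydroxy-2,3-diisopropoxycyclobut-2-en-1-one (racemic) | CC(C)OC1=C(OC(C)C)C(O)C1=O | intermediate
3 | 3-isopropoxycyclobut-3-ene-1,2-dione (isopropyl semisquarate) | CC(C)OC1=CC(=O)C1=O | intermediate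
4 | 2-ethoxy-3,4-dihydro-2H-pyran (racemic) | CCOC1CCC=CO1 | starting material
5 | (6-ethoxy-5,6-dihydro-4H-pyran-2-yl)lithium (racemic) | CCOC1CCC=C([Li])O1 | intermediate
6 | lithium 1-(6-ethoxy-5,6-dihydro-4H-pyran-2-yl)-2-isopropoxy-4-oxocyclobut-2-en-1-olate (diastereomer mixture) | [Li+].CCOC1CCC=C(O1)C1([O-])C(OC(C)C)=CC1=O | intermediate
7 | 4-[(tert-butyldimethylsilyl)oxy]-4-(6-ethoxy-5,6-dihydro-4H-pyran-2-yl)-3-isopropoxycyclobut-2-en-1-one (diastereomer mixture) | CCOC1CCC=C(O1)C1(O[Si](C)(C)C(C)(C)C)C(OC(C)C)=CC1=O | intermediate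
8 | (3Z)-4-[(tert-butyldimethylsilyl)oxy]-4-(6-ethoxy-5,6-dihydro-4H-pyran-2-yl)-3-isopropoxybuta-1,3-dien-1-one (pyranyl cis to the ketene carbon; racemic) | O=C=C/C(OC(C)C)=C(\C1=CCCC(OCC)O1)O[Si](C)(C)C(C)(C)C | intermediate
9 | 8-[(tert-butyldimethylsilyl)oxy]-2-ethoxy-7-isopropoxy-2,3,4,4a-tetrahydro-5H-chromen-5-one (diastereomer mixture) | CCOC1CCC2C(=O)C=C(OC(C)C)C(O[Si](C)(C)C(C)(C)C)=C2O1 | intermediate
10 | 8-[(tert-butyldimethylsilyl)oxy]-2-ethoxy-7-isopropoxychroman-5-ol (racemic) | CCOC1CCc2c(O)cc(OC(C)C)c(O[Si](C)(C)C(C)(C)C)c2O1 | intermediate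
11 | tert-butyl[(2-ethoxy-5,7-diisopropoxychroman-8-yl)oxy]dimethylsilane (racemic) | CCOC1CCc2c(OC(C)C)cc(OC(C)C)c(O[Si](C)(C)C(C)(C)C)c2O1 | intermediate
12 | 2-fluoro-3-methoxybenzaldehyde | COc1cccc(C=O)c1F | starting material
13 | cesium 2-ethoxy-5,7-diisopropoxychroman-8-olate (racemic) | [Cs+].CCOC1CCc2c(OC(C)C)cc(OC(C)C)c([O-])c2O1 | intermediate
14 | 2-[(2-ethoxy-5,7-diisopropoxychroman-8-yl)oxy]-3-methoxybenzaldehyde (racemic) | CCOC1CCc2c(OC(C)C)cc(OC(C)C)c(Oc3c(C=O)cccc3OC)c2O1 | intermediate
15 | 2-[(2-ethoxy-5,7-diisopropoxychroman-8-yl)oxy]-3-methoxyphenyl formate (racemic) | CCOC1CCc2c(OC(C)C)cc(OC(C)C)c(Oc3c(OC=O)cccc3OC)c2O1 | intermediate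
16 | 2-[(2-ethoxy-5,7-diisopropoxychroman-8-yl)oxy]-3-methoxyphenol (racemic) | CCOC1CCc2c(OC(C)C)cc(OC(C)C)c(Oc3c(O)cccc3OC)c2O1 | intermediate
17 | 2-[(2-ethoxy-5,7-diisopropoxychroman-8-yl)oxy]-6-(hydroxymethyl)-3-methoxyphenol (racemic) | CCOC1CCc2c(OC(C)C)cc(OC(C)C)c(Oc3c(O)c(CO)ccc3OC)c2O1 | intermediate
18 | 3-[(2-ethoxy-5,7-diisopropoxychroman-8-yl)oxy]-2-hydroxy-4-methoxybenzaldehyde (racemic) | CCOC1CCc2c(OC(C)C)cc(OC(C)C)c(Oc3c(O)c(C=O)ccc3OC)c2O1 | intermediate
19 | ethyl (2Z)-3-{3-[(2-ethoxy-5,7-diisopropoxychroman-8-yl)oxy]-2-hydroxy-4-methoxyphenyl}prop-2-enoate (racemic) | CCOC(=O)/C=C\c1ccc(OC)c(Oc2c(OC(C)C)cc(OC(C)C)c3CCC(OCC)Oc23)c1O | intermediate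
20 | 8-[(2-ethoxy-5,7-diisopropoxychroman-8-yl)oxy]-7-methoxy-2H-chromen-2-one (racemic) | CCOC1CCc2c(OC(C)C)cc(OC(C)C)c(Oc3c(OC)ccc4ccc(=O)oc34)c2O1 | intermediate
21 | 8-[(2-hydroxy-5,7-diisopropoxychroman-8-yl)oxy]-7-methoxy-2H-chromen-2-one (racemic lactol) | COc1ccc2ccc(=O)oc2c1Oc1c(OC(C)C)cc(OC(C)C)c2CCC(O)Oc12 | intermediate
22 | 8-[(5,7-diisopropoxy-2-oxochroman-8-yl)oxy]-7-methoxy-2H-chromen-2-one | COc1ccc2ccc(=O)oc2c1Oc1c(OC(C)C)cc(OC(C)C)c2CCC(=O)Oc12 | intermediate
23 | 8-[(5,7-diisopropoxy-2-oxo-2H-chromen-8-yl)oxy]-7-methoxy-2H-chromen-2-one | COc1ccc2ccc(=O)oc2c1Oc1c(OC(C)C)cc(OC(C)C)c2ccc(=O)oc12 | intermediate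
24 | 8-[(5,7-dihydroxy-2-oxo-2H-chromen-8-yl)oxy]-7-methoxy-2H-chromen-2-one (achiral) | COc1ccc2ccc(=O)oc2c1Oc1c(O)cc(O)c2ccc(=O)oc12 | target

Total step count: 11. Longest linear sequence: 11 steps (1 to 24); 4 and 12 enter as commercial materials.

Steps most likely to fail

Step 3. The bulky silyloxy group may erode the outward-rotation preference, or silicon may be lost or transferred at the temperature needed, so that the ketene is diverted before the 6π closure. The fallback sets out from lithium alkoxide 6 and moves the differentiation of the two para oxygens to after ring formation. Alkoxide 6 is protonated with aqueous NH4Cl at −78 °C instead of being silylated, giving the free carbinol 4-(6-ethoxy-5,6-dihydro-4H-pyran-2-yl)-4-hydroxy-3-isopropoxycyclobut-2-en-1-one F1. This is the classical substrate for the rearrangement and should give, on heating in degassed toluene or p-xylene, the hydroquinone 2-ethoxy-7-isopropoxychromane-5,8-diol F2. The two phenols are then told apart by hindrance: 2-bromopropane and K2CO3 in DMF under argon should alkylate the C5 hydroxyl (flanked by CH2 and H) and spare the C8 hydroxyl (flanked by two oxygens), giving 2-ethoxy-5,7-diisopropoxychroman-8-ol F3. SNAr of F3 with 12 (K2CO3, DMF, 100 °C) comes back to the route at 14. This fallback also covers a failure of the silyl capture in step 2.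

Step 5. Addition of a doubly ortho-flanked phenoxide to a fluoroarene activated by a single formyl group and crowded by the neighbouring methoxy group may be slow, so that base-mediated degradation of the aldehyde takes over. The fallback sets out from 11 and replaces addition–elimination by copper-catalysed C–O coupling. Phenoxide 13 is released with CsF and coupled with 2-bromo-3-methoxybenzaldehyde (CuI, picolinic acid, K3PO4, DMSO, 90 °C; Ullmann-type diaryl ether synthesis), coming back to the route at 14 without new intermediates.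

Step 9. Acid opening of the acetal exposes an electron-rich phenol–aldehyde tautomer to the oxidant, so ring oxidation may compete with oxidation at the lactol carbon. The fallback sets out from 20 and reverses the order of the two oxidations. DDQ (1,4-dioxane, 80 °C) first dehydrogenates C3'–C4' to the allylic acetal 8-[(2-ethoxy-5,7-diisopropoxy-2H-chromen-8-yl)oxy]-7-methoxy-2H-chromen-2-one F4. F4 is then oxidised under anhydrous, buffered conditions (pyridinium chlorochromate [C5H5NH][CrO3Cl], NaOAc, CH2Cl2, rt) directly to the coumarin, coming back to the route at 23 and bypassing 22.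

Further compounds
F1 | step 3 | 4-(6-ethoxy-5,6-dihydro-4H-pyran-2-yl)-4-hydroxy-3-isopropoxycyclobut-2-en-1-one (diastereomer mixture) | CCOC1CCC=C(O1)C1(O)C(OC(C)C)=CC1=O
F2 | step 3 | 2-ethoxy-7-isopropoxychromane-5,8-diol (racemic) | CCOC1CCc2c(O)cc(OC(C)C)c(O)c2O1
F3 | step 3 | 2-ethoxy-5,7-diisopropoxychroman-8-ol (racemic) | CCOC1CCc2c(OC(C)C)cc(OC(C)C)c(O)c2O1
F0 | step 5 | none | none
F4 | step 9 | 8-[(2-ethoxy-5,7-diisopropoxy-2H-chromen-8-yl)oxy]-7-methoxy-2H-chromen-2-one (racemic) | COc1ccc2ccc(=O)oc2c1Oc1c(OC(C)C)cc(OC(C)C)c2C=CC(OCC)Oc12
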